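**Abbreviations used throughout:** geranyl = (2E)-3,7-dimethylocta-2,6-dien-1-yl; prenyl = 3-methylbut-2-en-1-yl; MOM = methoxymethyl; TIPS = triisopropylsilyl; ArB = 2-geranyl-4-methoxy-3-(methoxymethoxy)phenyl.

## Analysis of the target

The target is a (2S)-flavanone: a chroman-4-one in which aromatic ring A is fused to the oxygen heterocycle ring C, with aryl ring B on C2. C2 is the only stereocentre. It is benzylic, bonded to O1 and β to the C4 carbonyl, so it can be lost by reversible opening of ring C, either by β-elimination of the ring A phenoxide under base or by ionisation of C2–O1 under acid; the C4' methoxy group para to C1' makes that cation easy to reach. Ring A is fully differentiated: O1 on C8a, a free hydroxyl on C5 (hydrogen-bonded to C4=O), prenyl on C6, methoxy on C7 and hydrogen on C8. Ring B carries four contiguous substituents: the bond from C1' to C2, geranyl on C2', hydroxyl on C3' and methoxy on C4'. There are three trisubstituted alkenes, one of them the E alkene of the geranyl chain, and both phenols sit next to an allylic chain (5-OH/6-prenyl and 3'-OH/2'-geranyl), so strong Brønsted or Lewis acids, hydrogenation and unselective electrophiles are excluded. The difficulty is the crowded 1,2,3,4-pattern of ring B, an epimerisable stereocentre, and a late stage that must avoid strong acid. The strategy rests on the C3' hydroxyl flanked by the C4' methoxy group and the C2' geranyl group: an oxygen next to a methoxy-bearing carbon is what the ring oxygen and C3 of 3-methoxyfuran become when the furan is turned into a benzene ring by cycloaddition to an alkyne and opening of the oxygen bridge.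

## Retrosynthetic reasoning

**Unveiling the phenols (30 ⇒ 29 ⇒ 28).** O3' is carried as a MOM acetal in 29 and O5 as a methyl ether in 28. The O5 methyl ether is the only one that can share a metal chelate with the C4 carbonyl, so it can be cleaved selectively after ring C exists. This lets ring A come from a symmetric 3,5-dimethoxyaryl unit; the difference between O5 and O7 is made by the carbonyl group, not by fragment synthesis.

**C4–C4a (28 ⇒ 25).** Ring C is opened at the aryl–carbonyl bond. The polarity chosen is an aryl–metal on ring A (from the aryl iodide in 25) attacking C4 at the acid oxidation level, held as an N-methoxy-N-methylamide. The acid-promoted alternative (Friedel–Crafts acylation) is not used because C2–O1 in the open-chain precursor is a para-methoxybenzylic aryl ether that would ionise, and the alkenes would be protonated. The forward step must exchange iodine for lithium faster than anything else happens and close a six-membered ring without disturbing C2.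

**C4 oxidation level (25 ⇒ 24 ⇒ 22 ⇒ 20).** The amide carbon is traced back to the terminal carbon of a vinyl group in 20. That vinyl group is the only monosubstituted alkene in the molecule, so a bulky borane can pick it out from the three trisubstituted alkenes. The stereocentre is not involved.

**C2–O1 (20 ⇒ 12 + 18).** The benzylic C–O bond is cut to the linear cinnamyl carbonate 12 and the ring A iodophenol 18. This is the convergent union of the two halves and the point where C2 is set, by catalyst-controlled allylic substitution at the aryl-bearing terminus. Forming the stereocentre in a C–O bond-forming step under basic conditions avoids both an acid-labile carbinol and a late reduction.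

**Ring A fragment (18 ⇒ 17 ⇒ 16 ⇒ 14 ⇒ 13).** The C–I bond is removed first; the two positions ortho to the hydroxyl of 17 are equivalent, so only one mono-iodide can form. The prenyl group is then removed from the carbon between the two methoxy groups, the position that directed metalation of the silyl ether 14 reaches. This leads back to 3,5-dimethoxyphenol 13.

**Cinnamyl carbonate (12 ⇒ 11 ⇒ 10 ⇒ 8 ⇒ 7 ⇒ 6).** The three-carbon allyl unit is reduced to the benzoate carbon of 6 by standard two-carbon homologation (reduction, oxidation with in situ olefination, reduction, carbonate formation) after protection of O3'.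

**Ring B (6 ⇒ 3 + 4).** The benzene ring is cut at C2'–C3' and C1'–C6'. This gives 3-methoxyfuran 4, which supplies C3', C4', C5', C6', the methoxy group and the phenol oxygen, and the alkynoate 3, which supplies C1' with its carboxyl carbon and C2' with the geranyl group. The cut is made here because it delivers all four neighbouring substituents in one step and avoids any substitution on a ring position flanked by two groups. The forward reaction must add in one orientation and open the bridge in one direction.

**Alkynoate (3 ⇒ 1 + 2).** The bond between the alkyne terminus and C1 of the geranyl chain is cut to methyl propiolate 1 and geranyl bromide 2. The E alkene is bought, not made.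

## Alternatives that were turned down

**Alternative 1:** The disconnection is C2–C3 of ring C, back to the enol acetal A1 (a 2-aryl-4-methylidene-4H-1,3-benzodioxine carrying the ring A and ring B substituents). In the forward key step a confined chiral Brønsted acid of the imidodiphosphorimidate class cleaves the acetal C–O bond on the enol side, and the freed enol adds through carbon to the O-aryl oxocarbenium ion inside the chiral anion pocket (a Petasis–Ferrier rearrangement). This gives the flavanone A2, which is the same compound as 28 here.
- For: ring C and the stereocentre arise in one catalytic step from a racemic acetal. No aryl iodide or organolithium is needed, and the sequence after union of the fragments is shorter than in the chosen route.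
- Against: a very strong acid meets three trisubstituted alkenes and a MOM acetal. Protonation of the enol ether carbon competes with acetal ionisation. The oxocarbenium ion carries an ortho-geranyl aryl group that fits a confined pocket poorly. A1 also needs the tetrasubstituted ring B aldehyde, so the hardest ring is not addressed.
- Comparison: Alternative 1 is stronger on step count. The chosen route offers a ring B construction and keeps every alkene-bearing intermediate under neutral or basic conditions until the last step.

**Alternative 2:** The disconnection is C4a–C4, C4–C3 and O1–C2, back to iodophenol 18 (the same ring A piece as here) and the ring B arylalkyne A3. In the forward key step zerovalent palladium inserts into the C–I bond, the acylpalladium formed under carbonylative conditions couples with the alkyne, and the phenol closes onto the ynone to give the flavone A4. An enantioselective conjugate reduction of C2=C3 must follow.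
- For: three bonds in one step, full convergence, a robust achiral intermediate, and about four steps fewer than here. On step economy this alternative is stronger.
- Against: 5-exo closure to the aurone competes. The stereocentre is then set last, by hydride delivery to a β,β-disubstituted, electron-rich chromone whose β-aryl group is ortho-substituted. Hydrogenation catalysts that reduce flavones would also touch the three alkenes. Over-reduction to the flavan-4-ol and base-induced opening of ring C are likely.
- Comparison: the chosen route sets C2 early in a C–O bond-forming step and carries it through steps that cannot epimerise it, in place of the shorter sequence.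

**Alternative 3:** The disconnection is ring A itself (C5–C6, C7–C8, C4a–C5), back to the diazoketone A5 built on a chiral 2-aryl-2,3-dihydropyran-4-one and the methoxyalkyne A6. In the forward key step light triggers a Wolff rearrangement to a vinylketene, which adds to the alkyne; the cyclobutenone opens and recloses to the phenol (Danheiser benzannulation). This gives A7, which is the same compound as 29 here.
- For: all ring A substituents are placed with regiocontrol and the C5 hydroxyl emerges free, so no selective demethylation is needed. On this point Alternative 3 is stronger. The stereocentre would come from a reliable asymmetric hetero-Diels–Alder reaction.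
- Against: irradiation of a vinylogous ester in a molecule with three trisubstituted alkenes invites [2+2] photocycloaddition and E/Z scrambling of the geranyl alkene. The ketene intermediates can be trapped by those alkenes. 1-Methoxyalkynes are labile, and the diazoketone needs several steps. Ring B again has to be made separately.
- Comparison: the chosen route uses only thermal, ground-state steps after ring B is built and accepts a chelation-controlled demethylation in exchange.

Key step: step 2

## Route

Assumption: the sense of induction of the iridium catalyst in step 12 is taken to follow that of simple cinnamyl carbonates; both ligand antipodes are available, so the S configuration at C2 can be reached in either case.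

Step 1
Reactants: 1 methyl propiolate; 2 geranyl bromide
Product: 3 methyl (5E)-6,10-dimethylundeca-5,9-dien-2-ynoate
Conditions: CuI (10 mol%), K2CO3 (1.5 equiv), DMF, 20 °C, degassed
Reagents that add atoms: none
Why: Copper-catalysed allylation of a terminal alkyne: the copper acetylide formed under carbonate base displaces the primary allylic bromide at its unsubstituted carbon, so the E alkene is kept; the weak base and room temperature are chosen to keep the skipped enynoate from isomerising to the allenoate.

Step 2
Reactants: 3 methyl (5E)-6,10-dimethylundeca-5,9-dien-2-ynoate; 4 3-methoxyfuran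
Product: 6 methyl 2-geranyl-3-hydroxy-4-methoxybenzoate, via oxanorbornadiene cycloadduct 5 (not isolated)
Conditions: 4 (2.5 equiv), Me2AlCl (1.2 equiv), CH2Cl2, −78 → −20 °C; aq. potassium sodium tartrate
Reagents that add atoms: none
Why: Me2AlCl binds the ester carbonyl and lowers the alkyne LUMO; furan C2, the β carbon of the enol ether and the site of the largest HOMO coefficient, bonds to the alkynoate β carbon (the one bearing the geranyl CH2) and furan C5 bonds to the ester-bearing carbon in a strongly asynchronous [4+2] cycloaddition that gives the 7-oxanorbornadiene 5. The aluminium then assists heterolysis of the bridge C–O bond at the old furan C5, because only there is the cation an allyl cation that ends on the methoxy-bearing carbon (a vinylogous oxocarbenium ion); the oxygen therefore stays on the old furan C2, between the methoxy carbon and the geranyl carbon, and loss of the proton from that carbon aromatises to the aluminium phenoxide of 6. The closest known reaction type is the Diels–Alder reaction of furans, 3-alkoxyfurans included, with alkynoates followed by opening of the oxanorbornadiene to a phenol. The one ring closed is ring B, by [4+2] cycloaddition (C2'–C3' and C1'–C6') and aromatisation; the two bridgehead stereocentres of 5 are transient and are erased, so no stereocentre has to be controlled. Two regioselectivities are needed, the orientation of the addition and the direction of the opening, and both are set by the single methoxy group of 4; a reversed orientation would put the ester, not the geranyl group, next to the hydroxyl. Chemoselectivity against the geranyl alkenes is also needed: Me2AlCl is chosen because its Al–CH3 bonds consume HCl and the proton released on aromatisation, so no Brønsted acid is present to start cation–olefin cyclisation and the E alkene is untouched. The internal alkynoate is a weak dienophile, which is why the furan is used in excess and the Lewis acid in a full equivalent.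

Step 3
Reactants: 6 methyl 2-geranyl-3-hydroxy-4-methoxybenzoate
Product: 7 methyl 2-geranyl-4-methoxy-3-(methoxymethoxy)benzoate
Conditions: MOMCl, i-Pr2NEt, CH2Cl2, 0 → 40 °C
Reagents that add atoms: chloromethyl methyl ether, COCCl
Why: O-alkylation of the hindered phenol with a reactive α-chloro ether; the acetal withstands hydride, base, organolithium and the oxidations that follow and is removed with dilute acid at the end.

Step 4
Reactants: 7 methyl 2-geranyl-4-methoxy-3-(methoxymethoxy)benzoate
Product: 8 [2-geranyl-4-methoxy-3-(methoxymethoxy)phenyl]methanol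
Conditions: i-Bu2AlH (2.5 equiv), CH2Cl2, −78 → 0 °C; aq. potassium sodium tartrate
Reagents that add atoms: none
Why: Aluminium hydride reduction of the benzoate to the benzylic alcohol; isolated trisubstituted alkenes and the MOM acetal are inert under these conditions.

Step 5
Reactants: 8 [2-geranyl-4-methoxy-3-(methoxymethoxy)phenyl]methanol
Product: 10 ethyl (2E)-3-[2-geranyl-4-methoxy-3-(methoxymethoxy)phenyl]prop-2-enoate, via aldehyde 9 (not isolated)
Conditions: MnO2 (10 equiv), Ph3P=CHCO2Et (1.3 equiv), CH2Cl2, 40 °C
Reagents that add atoms: ethyl (triphenylphosphoranylidene)acetate, CCOC(=O)C=P(c1ccccc1)(c1ccccc1)c1ccccc1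
Why: Tandem oxidation–Wittig reaction: MnO2 oxidises only the benzylic alcohol and the aldehyde is trapped as it forms by the stabilised ylide, which gives the E enoate; neither acid nor base is present.

Step 6
Reactants: 10 ethyl (2E)-3-[2-geranyl-4-methoxy-3-(methoxymethoxy)phenyl]prop-2-enoate
Product: 11 (2E)-3-[2-geranyl-4-methoxy-3-(methoxymethoxy)phenyl]prop-2-en-1-ol
Conditions: i-Bu2AlH (2.2 equiv), CH2Cl2, −78 °C; aq. potassium sodium tartrate
Reagents that add atoms: none
Why: 1,2-Reduction of the enoate to the allylic alcohol at low temperature, with the E alkene retained.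

Step 7
Reactants: 11 (2E)-3-[2-geranyl-4-methoxy-3-(methoxymethoxy)phenyl]prop-2-en-1-ol
Product: 12 (2E)-3-[2-geranyl-4-methoxy-3-(methoxymethoxy)phenyl]prop-2-en-1-yl methyl carbonate
Conditions: ClCO2Me, pyridine, CH2Cl2, 0 °C
Reagents that add atoms: methyl chloroformate, COC(=O)Cl
Why: O-acylation gives the linear allylic carbonate needed for iridium-catalysed allylic substitution; the medium stays basic because the para-methoxycinnamyl system ionises easily.

Step 8
Reactants: 13 3,5-dimethoxyphenol
Product: 14 (3,5-dimethoxyphenoxy)triisopropylsilane
Conditions: TIPSCl, imidazole, DMF, 20 °C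
Reagents that add atoms: chlorotriisopropylsilane, CC(C)[Si](Cl)(C(C)C)C(C)C
Why: Silylation of the phenol; the bulky silyl ether is a poor metalation director and shields the two positions next to it.

Step 9
Reactants: 14 (3,5-dimethoxyphenoxy)triisopropylsilane
Product: 16 (3,5-dimethoxy-4-prenylphenoxy)triisopropylsilane, via aryllithium 15 (not isolated)
Conditions: n-BuLi (1.1 equiv), THF, 0 → 20 °C; CuBr·SMe2 (10 mol%), prenyl bromide, −78 → 0 °C
Reagents that add atoms: 1-bromo-3-methylbut-2-ene, CC(C)=CCBr
Why: Directed ortho-metalation at the carbon between the two methoxy groups, the doubly activated and unshielded site, followed by copper-catalysed alkylation at the primary carbon of the allylic bromide; this puts the prenyl group para to the oxygen that becomes O1.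

Step 10
Reactants: 16 (3,5-dimethoxy-4-prenylphenoxy)triisopropylsilane
Product: 17 3,5-dimethoxy-4-prenylphenol
Conditions: n-Bu4NF (1.1 equiv), THF, 0 °C; aq. NH4Cl
Reagents that add atoms: none
Why: Fluoride cleaves the aryl silyl ether; nothing else in the molecule responds.

Step 11
Reactants: 17 3,5-dimethoxy-4-prenylphenol
Product: 18 2-iodo-3,5-dimethoxy-4-prenylphenol
Conditions: I2 (1.0 equiv), NaHCO3, THF/H2O, 0 °C
Reagents that add atoms: iodine, II
Why: Electrophilic aromatic iodination of the phenoxide at one of two equivalent positions ortho to the hydroxyl; the phenoxide ring should react far faster with I2 than the prenyl alkene, which has no neighbouring hydroxyl to trap an iodonium ion, and one equivalent of iodine limits di-iodination.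

Step 12
Reactants: 18 2-iodo-3,5-dimethoxy-4-prenylphenol; 12 (2E)-3-[2-geranyl-4-methoxy-3-(methoxymethoxy)phenyl]prop-2-en-1-yl methyl carbonate
Product: 20 1-[(1S)-1-(2-iodo-3,5-dimethoxy-4-prenylphenoxy)prop-2-en-1-yl]-2-geranyl-4-methoxy-3-(methoxymethoxy)benzene, via sodium aryloxide 19 (not isolated)
Conditions: 18, NaH, THF, 0 °C; then 12, [Ir(cod)Cl]2 (2 mol%), (Sa,Sc,Sc)-O,O'-(1,1'-binaphthalene-2,2'-diyl) N,N-bis[1-(2-methoxyphenyl)ethyl]phosphoramidite (4 mol%, preactivated with n-PrNH2), THF, 50 °C
Reagents that add atoms: none
Why: Iridium-catalysed asymmetric allylic etherification: the cyclometalated iridium phosphoramidite complex ionises the carbonate and the aryloxide attacks the aryl-substituted terminus of the allyl complex on the face away from the metal, giving the branched ether. The ligand fixes which allyl face is bound and so sets C2 as S; the ortho-methoxyphenyl ligand is chosen because the cinnamyl unit is ortho-substituted.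

Step 13
Reactants: 20 1-[(1S)-1-(2-iodo-3,5-dimethoxy-4-prenylphenoxy)prop-2-en-1-yl]-2-geranyl-4-methoxy-3-(methoxymethoxy)benzene
Product: 22 (3S)-3-ArB-3-(2-iodo-3,5-dimethoxy-4-prenylphenoxy)propan-1-ol, via B-alkyl-9-BBN adduct 21 (not isolated)
Conditions: 9-BBN (1.5 equiv), THF, 0 → 20 °C; NaOH (3 M aq.), H2O2 (30%), 0 °C
Reagents that add atoms: hydrogen peroxide, OO
Why: Hydroboration–oxidation: the bulky borane adds anti-Markovnikov to the only monosubstituted alkene and leaves the three trisubstituted alkenes alone; C2 is not involved and keeps its configuration.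

Step 14
Reactants: 22 (3S)-3-ArB-3-(2-iodo-3,5-dimethoxy-4-prenylphenoxy)propan-1-ol
Product: 24 (3S)-3-ArB-3-(2-iodo-3,5-dimethoxy-4-prenylphenoxy)propanoic acid, via aldehyde 23 (not isolated)
Conditions: TEMPO (20 mol%), PhI(OAc)2 (2.5 equiv), MeCN/pH 7 phosphate buffer, 20 °C
Reagents that add atoms: water, O
Why: Oxoammonium-catalysed oxidation of the primary alcohol through the aldehyde hydrate to the acid at neutral pH; the reagent does not epoxidise or halogenate alkenes or electron-rich arenes, and the buffer protects the benzylic aryl ether.

Step 15
Reactants: 24 (3S)-3-ArB-3-(2-iodo-3,5-dimethoxy-4-prenylphenoxy)propanoic acid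
Product: 25 (3S)-N-methoxy-N-methyl-3-ArB-3-(2-iodo-3,5-dimethoxy-4-prenylphenoxy)propanamide
Conditions: MeNH(OMe)·HCl, EDCI·HCl, HOBt, N-methylmorpholine, CH2Cl2, 0 → 20 °C
Reagents that add atoms: N,O-dimethylhydroxylamine hydrochloride, CNOC.Cl
Why: Carbodiimide amidation; the weak base and low temperature are chosen to avoid β-elimination of the aryloxide from the activated ester.

Step 16
Reactants: 25 (3S)-N-methoxy-N-methyl-3-ArB-3-(2-iodo-3,5-dimethoxy-4-prenylphenoxy)propanamide
Product: 28 (2S)-2-ArB-5,7-dimethoxy-6-prenylchroman-4-one, via aryllithium 26 (not isolated), via lithium hemiaminal 27 (not isolated)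
Conditions: t-BuLi (2.1 equiv), THF, −78 °C; aq. NH4Cl
Reagents that add atoms: none
Why: Parham cyclisation: iodine–lithium exchange at −78 °C is faster than proton transfer or intermolecular carbonyl addition, and the aryllithium adds to the N-methoxy-N-methylamide to close the six-membered ring as a stable chelate that releases the ketone only on quench, so neither over-addition nor enolisation with loss of the aryloxide can follow. This non-acidic closure is used because the benzylic C2–O1 ether and the alkenes would not survive Friedel–Crafts conditions; C2 is untouched.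

Step 17
Reactants: 28 (2S)-2-ArB-5,7-dimethoxy-6-prenylchroman-4-one
Product: 29 (2S)-2-ArB-5-hydroxy-7-methoxy-6-prenylchroman-4-one
Conditions: MgI2·OEt2 (3 equiv), THF, 45 °C; aq. NH4Cl, Na2S2O3
Reagents that add atoms: none
Why: Chelation-controlled demethylation: magnesium held between the C4 carbonyl and O5 activates only the peri methyl ether toward attack of iodide at the methyl carbon, while the 7- and 4'-methyl ethers have no such chelate. This reagent class is known to spare prenyl groups on 5-methoxyflavanones; the lowest temperature that turns over is used so that ring C is not opened.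

Step 18
Reactants: 29 (2S)-2-ArB-5-hydroxy-7-methoxy-6-prenylchroman-4-one
Product: 30 (2S)-2-(2-geranyl-3-hydroxy-4-methoxyphenyl)-5-hydroxy-7-methoxy-6-prenylchroman-4-one (CNP0241771.1)
Conditions: HCl (3 M aq.), MeOH/THF, 20 °C
Reagents that add atoms: none
Why: Acid-catalysed acetal exchange with methanol removes the MOM group; dilute acid at room temperature is the usual way to unmask ortho-prenylphenols, the chelated 5-hydroxyl is a poor nucleophile toward its prenyl neighbour, and the reaction is stopped at full conversion.

## Compound list

1 | methyl propiolate | C#CC(=O)OC | starting material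
2 | geranyl bromide, (2E)-1-bromo-3,7-dimethylocta-2,6-diene | CC(C)=CCC/C(C)=C/CBr | starting material
3 | methyl (5E)-6,10-dimethylundeca-5,9-dien-2-ynoate | COC(=O)C#CC/C=C(\C)CCC=C(C)C | intermediate
4 | 3-methoxyfuran | COc1ccoc1 | starting material
5 | methyl 3-geranyl-5-methoxy-7-oxabicyclo[2.2.1]hepta-2,5-diene-2-carboxylate (racemic) | COC(=O)C1=C(C/C=C(\C)CCC=C(C)C)C2OC1C=C2OC | intermediate (not isolated)
6 | methyl 2-geranyl-3-hydroxy-4-methoxybenzoate | COC(=O)c1ccc(OC)c(O)c1C/C=C(\C)CCC=C(C)C | intermediate
7 | methyl 2-geranyl-4-methoxy-3-(methoxymethoxy)benzoate | COC(=O)c1ccc(OC)c(OCOC)c1C/C=C(\C)CCC=C(C)C | intermediate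
8 | [2-geranyl-4-methoxy-3-(methoxymethoxy)phenyl]methanol | OCc1ccc(OC)c(OCOC)c1C/C=C(\C)CCC=C(C)C | intermediate
9 | 2-geranyl-4-methoxy-3-(methoxymethoxy)benzaldehyde | O=Cc1ccc(OC)c(OCOC)c1C/C=C(\C)CCC=C(C)C | intermediate (not isolated)
10 | ethyl (2E)-3-[2-geranyl-4-methoxy-3-(methoxymethoxy)phenyl]prop-2-enoate | CCOC(=O)/C=C/c1ccc(OC)c(OCOC)c1C/C=C(\C)CCC=C(C)C | intermediate
11 | (2E)-3-[2-geranyl-4-methoxy-3-(methoxymethoxy)phenyl]prop-2-en-1-ol | OC/C=C/c1ccc(OC)c(OCOC)c1C/C=C(\C)CCC=C(C)C | intermediate
12 | (2E)-3-[2-geranyl-4-methoxy-3-(methoxymethoxy)phenyl]prop-2-en-1-yl methyl carbonate | COC(=O)OC/C=C/c1ccc(OC)c(OCOC)c1C/C=C(\C)CCC=C(C)C | intermediate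
13 | 3,5-dimethoxyphenol | COc1cc(O)cc(OC)c1 | starting material
14 | (3,5-dimethoxyphenoxy)triisopropylsilane | COc1cc(OC)cc(O[Si](C(C)C)(C(C)C)C(C)C)c1 | intermediate
15 | [2,6-dimethoxy-4-(triisopropylsilyloxy)phenyl]lithium | [Li]c1c(OC)cc(O[Si](C(C)C)(C(C)C)C(C)C)cc1OC | intermediate (not isolated)
16 | (3,5-dimethoxy-4-prenylphenoxy)triisopropylsilane | COc1cc(O[Si](C(C)C)(C(C)C)C(C)C)cc(OC)c1CC=C(C)C | intermediate
17 | 3,5-dimethoxy-4-prenylphenol | COc1cc(O)cc(OC)c1CC=C(C)C | intermediate
18 | 2-iodo-3,5-dimethoxy-4-prenylphenol | COc1cc(O)c(I)c(OC)c1CC=C(C)C | intermediate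
19 | sodium 2-iodo-3,5-dimethoxy-4-prenylphenoxide | [Na+].[O-]c1cc(OC)c(CC=C(C)C)c(OC)c1I | intermediate (not isolated)
20 | 1-[(1S)-1-(2-iodo-3,5-dimethoxy-4-prenylphenoxy)prop-2-en-1-yl]-2-geranyl-4-methoxy-3-(methoxymethoxy)benzene | C=C[C@H](Oc1cc(OC)c(CC=C(C)C)c(OC)c1I)c1ccc(OC)c(OCOC)c1C/C=C(\C)CCC=C(C)C | intermediate
21 | 9-[(3S)-3-ArB-3-(2-iodo-3,5-dimethoxy-4-prenylphenoxy)propyl]-9-borabicyclo[3.3.1]nonane | C1CC2CCCC(C1)B2CC[C@H](Oc1cc(OC)c(CC=C(C)C)c(OC)c1I)c1ccc(OC)c(OCOC)c1C/C=C(\C)CCC=C(C)C | intermediate (not isolated)
22 | (3S)-3-ArB-3-(2-iodo-3,5-dimethoxy-4-prenylphenoxy)propan-1-ol | OCC[C@H](Oc1cc(OC)c(CC=C(C)C)c(OC)c1I)c1ccc(OC)c(OCOC)c1C/C=C(\C)CCC=C(C)C | intermediate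
23 | (3S)-3-ArB-3-(2-iodo-3,5-dimethoxy-4-prenylphenoxy)propanal | O=CC[C@H](Oc1cc(OC)c(CC=C(C)C)c(OC)c1I)c1ccc(OC)c(OCOC)c1C/C=C(\C)CCC=C(C)C | intermediate (not isolated)
24 | (3S)-3-ArB-3-(2-iodo-3,5-dimethoxy-4-prenylphenoxy)propanoic acid | OC(=O)C[C@H](Oc1cc(OC)c(CC=C(C)C)c(OC)c1I)c1ccc(OC)c(OCOC)c1C/C=C(\C)CCC=C(C)C | intermediate
25 | (3S)-N-methoxy-N-methyl-3-ArB-3-(2-iodo-3,5-dimethoxy-4-prenylphenoxy)propanamide | CON(C)C(=O)C[C@H](Oc1cc(OC)c(CC=C(C)C)c(OC)c1I)c1ccc(OC)c(OCOC)c1C/C=C(\C)CCC=C(C)C | intermediate
26 | aryllithium from 25 (lithium in place of iodine) | CON(C)C(=O)C[C@H](Oc1cc(OC)c(CC=C(C)C)c(OC)c1[Li])c1ccc(OC)c(OCOC)c1C/C=C(\C)CCC=C(C)C | intermediate (not isolated)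
27 | lithium (2S)-2-ArB-5,7-dimethoxy-4-[methoxy(methyl)amino]-6-prenylchroman-4-olate (C4 epimers) | CON(C)C1(O[Li])C[C@@H](c2ccc(OC)c(OCOC)c2C/C=C(\C)CCC=C(C)C)Oc2cc(OC)c(CC=C(C)C)c(OC)c21 | intermediate (not isolated)
28 | (2S)-2-ArB-5,7-dimethoxy-6-prenylchroman-4-one | O=C1C[C@@H](c2ccc(OC)c(OCOC)c2C/C=C(\C)CCC=C(C)C)Oc2cc(OC)c(CC=C(C)C)c(OC)c21 | intermediate
29 | (2S)-2-ArB-5-hydroxy-7-methoxy-6-prenylchroman-4-one | O=C1C[C@@H](c2ccc(OC)c(OCOC)c2C/C=C(\C)CCC=C(C)C)Oc2cc(OC)c(CC=C(C)C)c(O)c21 | intermediate
30 | (2S)-2-(2-geranyl-3-hydroxy-4-methoxyphenyl)-5-hydroxy-7-methoxy-6-prenylchroman-4-one (CNP0241771.1) | COc1ccc([C@@H]2CC(=O)c3c(cc(OC)c(CC=C(C)C)c3O)O2)c(C/C=C(\C)CCC=C(C)C)c1O | target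

## Step count and least certain steps

Total: 18 steps. Longest linear sequence: 14 steps (steps 1–7, then 12–18). The ring A branch (steps 8–11) is 4 steps.

**Step 2 (key step).** The β-alkyl alkynoate is a weak dienophile. The likely failures are Lewis-acid-induced oligomerisation of the furan before it adds, and protonation of the zwitterion formed after the first C–C bond in place of ring closure (conjugate addition of furan C2 without cycloaddition). A smaller risk is cation–olefin cyclisation of the geranyl chain if a proton source develops.
Fallback: ring B is taken from an aromatic starting material. Geranyl bromide 2 is converted with Bu3SnLi in THF into tributyl(geranyl)stannane F3. Purchased 2-bromo-3-hydroxy-4-methoxybenzaldehyde F1 is protected with MOMCl and i-Pr2NEt to give 2-bromo-4-methoxy-3-(methoxymethoxy)benzaldehyde F2. Stille coupling of F2 with F3 (Pd(PPh3)4, DMF, 90 °C) joins the allyl unit at its primary carbon and gives aldehyde 9, which is isolated. The route is rejoined at 9 and continues with the ylide of step 5 to 10.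

**Step 12.** Both partners are hindered (ortho-geranyl on the cinnamyl unit, ortho-iodine on the aryloxide). This can erode the branched-to-linear selectivity and the facial selectivity. The product is a doubly activated ether that the catalyst can re-ionise, which would scramble C2 with time.
Fallback: the C2–O1 bond is made by displacement at a reduced carbinol. Benzoate 7 undergoes Claisen condensation with the lithium enolate of N-methoxy-N-methylacetamide to give the β-keto amide 3-ArB-N-methoxy-N-methyl-3-oxopropanamide F4. Asymmetric transfer hydrogenation with RuCl(p-cymene)[(R,R)-TsDPEN] in HCO2H/Et3N gives (3R)-3-ArB-3-hydroxy-N-methoxy-N-methylpropanamide F5. Mitsunobu reaction of F5 with iodophenol 18 (PPh3, diisopropyl azodicarboxylate, toluene, 0 °C) inverts the carbinol and returns to the route at 25. This is shorter, but it depends on clean inversion at a cation-prone benzylic centre, which is why it is held in reserve.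

**Step 16.** Deprotonation next to the amide followed by β-elimination of the ring A aryloxide, or direct attack of t-BuLi on the amide, can compete with exchange and ring closure.
Fallback: the C4–C4a bond is formed under non-basic conditions. Alcohol 22 is oxidised with Dess–Martin periodinane (NaHCO3, CH2Cl2) to aldehyde 23, which is isolated. Intramolecular Nozaki–Hiyama–Kishi reaction (CrCl2, NiCl2 (cat.), DMF, 20 °C) gives (2S)-2-ArB-5,7-dimethoxy-6-prenylchroman-4-ol F6 as a mixture at C4. A second Dess–Martin oxidation returns to the route at 28.

**Step 11.** Attack of the iodinating agent on the prenyl alkene, or a second iodination at the other ortho position, would lower the yield of the mono-iodide.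
Fallback: the iodine is delivered as an electrophile to an aryllithium at −78 °C, where the alkene does not react. Phenol 17 is converted into 1,3-dimethoxy-5-(methoxymethoxy)-2-prenylbenzene F7 (MOMCl, i-Pr2NEt). Lithiation next to the MOM group (n-BuLi, THF, 0 °C) and quench with I2 at −78 °C gives 2-iodo-3,5-dimethoxy-1-(methoxymethoxy)-4-prenylbenzene F8. Dilute HCl in MeOH returns to the route at 18.

**Step 1.** Substitution with allylic transposition (attack at the tertiary carbon), base-induced migration of the triple bond into conjugation with the alkene, and oxidative dimerisation of the propiolate are the likely losses.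
Fallback: the ester is put on last. Geranyl bromide 2 is coupled with ethynylmagnesium bromide (CuBr·SMe2 (cat.), THF, 0 °C) to give (4E)-5,9-dimethyldeca-4,8-dien-1-yne F9. Deprotonation with n-BuLi at −78 °C and acylation with methyl chloroformate returns to the route at 3.

## Further compounds

F1 | step 2 | 2-bromo-3-hydroxy-4-methoxybenzaldehyde (purchased) | O=Cc1ccc(OC)c(O)c1Br
F2 | step 2 | 2-bromo-4-methoxy-3-(methoxymethoxy)benzaldehyde | O=Cc1ccc(OC)c(OCOC)c1Br
F3 | step 2 | tributyl[(2E)-3,7-dimethylocta-2,6-dien-1-yl]stannane | CCCC[Sn](CCCC)(CCCC)C/C=C(\C)CCC=C(C)C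
F4 | step 12 | 3-ArB-N-methoxy-N-methyl-3-oxopropanamide | CON(C)C(=O)CC(=O)c1ccc(OC)c(OCOC)c1C/C=C(\C)CCC=C(C)C
F5 | step 12 | (3R)-3-ArB-3-hydroxy-N-methoxy-N-methylpropanamide | CON(C)C(=O)C[C@@H](O)c1ccc(OC)c(OCOC)c1C/C=C(\C)CCC=C(C)C
F6 | step 16 | (2S)-2-ArB-5,7-dimethoxy-6-prenylchroman-4-ol (C4 epimers) | OC1C[C@@H](c2ccc(OC)c(OCOC)c2C/C=C(\C)CCC=C(C)C)Oc2cc(OC)c(CC=C(C)C)c(OC)c21
F7 | step 11 | 1,3-dimethoxy-5-(methoxymethoxy)-2-prenylbenzene | COCOc1cc(OC)c(CC=C(C)C)c(OC)c1
F8 | step 11 | 2-iodo-3,5-dimethoxy-1-(methoxymethoxy)-4-prenylbenzene | COCOc1cc(OC)c(CC=C(C)C)c(OC)c1I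
F9 | step 1 | (4E)-5,9-dimethyldeca-4,8-dien-1-yne | C#CC/C=C(\C)CCC=C(C)C
A1 | alternative 1 | 2-ArB-5,7-dimethoxy-4-methylidene-6-prenyl-4H-1,3-benzodioxine | C=C1OC(c2ccc(OC)c(OCOC)c2C/C=C(\C)CCC=C(C)C)Oc2cc(OC)c(CC=C(C)C)c(OC)c21
A2 | alternative 1 | (2S)-2-ArB-5,7-dimethoxy-6-prenylchroman-4-one | O=C1C[C@@H](c2ccc(OC)c(OCOC)c2C/C=C(\C)CCC=C(C)C)Oc2cc(OC)c(CC=C(C)C)c(OC)c21
A3 | alternative 2 | 1-ethynyl-2-geranyl-4-methoxy-3-(methoxymethoxy)benzene | C#Cc1ccc(OC)c(OCOC)c1C/C=C(\C)CCC=C(C)C
A4 | alternative 2 | 2-ArB-5,7-dimethoxy-6-prenylchromen-4-one | O=c1cc(-c3ccc(OC)c(OCOC)c3C/C=C(\C)CCC=C(C)C)oc2cc(OC)c(CC=C(C)C)c(OC)c12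
A5 | alternative 3 | (2S)-2-ArB-6-(2-diazoacetyl)-2,3-dihydro-4H-pyran-4-one | [N-]=[N+]=CC(=O)C1=CC(=O)C[C@@H](c2ccc(OC)c(OCOC)c2C/C=C(\C)CCC=C(C)C)O1
A6 | alternative 3 | 1-methoxy-5-methylhex-4-en-1-yne | COC#CCC=C(C)C
A7 | alternative 3 | (2S)-2-ArB-5-hydroxy-7-methoxy-6-prenylchroman-4-one | O=C1C[C@@H](c2ccc(OC)c(OCOC)c2C/C=C(\C)CCC=C(C)C)Oc2cc(OC)c(CC=C(C)C)c(O)c21
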